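You are asked when the target peaks in this flask and how high, and the midnight run is this very flask followed so far.

common to all: starting material 0.40 M

| flask | remark | time |
|---|---|---|
| midnight | the very flask that is asked about, followed so far |  |
| flask |  | 6.0 h |

midnight run (percent of the starting material charged)

| time / h | target / % | starting material / % |
|---|---|---|
| 0.0417 | 31 | 42 |
| 0.100 | 53 | 17 |
| 0.333 | 44 | 2 |
| 1.00 | 5 | 0 |
| 3.00 | 0 | 0 |

(each reading ± 1.5 percentage points)

- a reading or a percentage of target counts all its forms, free or not
- a reading of starting material is of its free form alone

1. time up to 6.0 h at which target stands highest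
2. the amount of target, in percent of the starting material charged, at that time

Start at the tail of the midnight run. By 0.333 h the starting material reads 2 %, so from there you may take the target's fall as plain first-order. The fall constant d, the logarithm of the ratio of the two late target readings over the time between them, is 3.26 h⁻¹.

Now let one first-order step with constant f feed the target while d removes it. Integrating gives a difference of two exponentials, with its peak at ln(f/d)/(f-d) and a height there of exp(-d t) of the charge. The starting material's fall to 17 % at 0.100 h gives f = 17.7 h⁻¹, so the peak comes at 0.117 h with 68.3 %.

That f is the weak link: the same curve gives 67.6 % at 0.100 h, where the midnight run reads 53 %. So take f from the tail instead. Run back to zero time, the tail stands at 130 % of the charge, which the closed form sets equal to f/(f-d). This gives a slower f of 14.0 h⁻¹, and I commit to a peak at 0.136 h with 64.3 %.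

The forecast says 0.16 h and 61 %, later and lower than mine, and notes that “the maximum falls unsampled between 0.1 and 0.33 h”.

The flask peaks at 0.150 h with 57.7 %.

    starting material ⇌ intermediate (K = 0.910, k = 0.00540 s⁻¹)
    intermediate → target (k = 0.0200 s⁻¹)
    starting material + target ⇌ idle adduct, settled at all times (K = 1.60 M⁻¹)
    target → over-reaction product (k = 9.20 × 10⁻⁴ s⁻¹)
    2 starting material → self-condensation product (k = 0.00110 M⁻¹ s⁻¹)

At that time the flask holds 8.08 % of self-condensation product, for which my curve has no place. The fall constant carries on: from the 5 % read at 1.00 h it gives 0.00737 % at 3.00 h, and the flask holds 0.00657 %. On the neighbouring flask, the same one read at 1.5 h, it gives 0.979 %, and that flask holds 0.944 % of target.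

Readings and results stem from a simulated flask for an exercise; noise was put on by code.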